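Numbering: ring A = O1, C2 (lactone C=O), C3 (bears C1', the acetoxy carbon of the butyl chain), C4 (bears Br), C5 (bears the exocyclic C6HBr).
Enabling feature: C2 is one carbon wedged between C3 and O1, and these two atoms are already joined the other way round ring A through C3=C4–C5. C2 can therefore be taken out as CO, leaving a halide on C3 and a C5 ketone oxygen locked on the same side of C3=C4.
Cuts, in retrosynthetic order: C6–Br; C2–C3 and O1–C2 (ring A opened, CO released); C3–I and C4–Br (back to a C3≡C4 ynone); the acetate ester bond; C4–C5 (acetylide plus acetyl donor).
Forward: the C8 chain is joined at C4–C5 and O-acetylated, the alkyne is dressed with I (C3) and Br (C4), ring A (the only ring) is closed with CO, and C6 is brominated last.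
Stereochemistry: C1' (R) comes from a lipase resolution of the racemic propargylic alcohol and is not touched again. The C3=C4 geometry comes from anti I/Br addition, and the (Z)-C5=C6 geometry from an elimination in which the new bromine avoids the C4 bromine.

Key step: step 5

Assumption: the lipase follows its usual size rule for secondary alcohols (ethynyl in the medium pocket, propyl in the large one), so the (S)-alcohol is esterified and the (R)-alcohol stays behind.

Step 1
Reactants: 1 rac-hex-1-yn-3-ol
Product: 2 (R)-hex-1-yn-3-ol
Conditions: immobilised Candida antarctica lipase B, vinyl acetate (0.7 equiv), MTBE, 30 °C, stopped past half conversion; chromatography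
Reagents that add atoms: none
Why: Lipase-catalysed kinetic resolution by irreversible transesterification: the (S)-alcohol is the fast-reacting enantiomer, so the C1' stereocentre is obtained as the unreacted (R)-alcohol, whose enantiomeric purity can be raised by letting the conversion run past one half.

Step 2
Reactants: 2 (R)-hex-1-yn-3-ol; 3 N-methoxy-N-methylacetamide
Product: 6 (R)-5-hydroxyoct-3-yn-2-one, via dilithium alkoxide-acetylide 4 (not isolated), via dilithium tetrahedral adduct 5 (not isolated)
Conditions: n-BuLi (2.1 equiv), THF, −78 °C; 3 (1.2 equiv), −78 to 0 °C; inverse quench into cold 1 M HCl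
Reagents that add atoms: N-methoxy-N-methylacetamide CON(C)C(C)=O
Why: Weinreb ketone synthesis on the O,C-dianion of a propargylic alcohol: the acetylide carbon is the more nucleophilic site, adduct 5 cannot collapse before the quench so no second addition occurs, and the inverse acidic quench protonates the released amine before it can add to the ynone and spares the base-sensitive C1'–H.

Step 3
Reactants: 6 (R)-5-hydroxyoct-3-yn-2-one; 7 acetic anhydride
Product: 8 (R)-2-oxooct-3-yn-5-yl acetate
Conditions: Ac2O (1.5 equiv), Sc(OTf)3 (1 mol %), MeCN, 0 °C
Reagents that add atoms: acetic anhydride CC(=O)OC(C)=O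
Why: Sc(OTf)3-catalysed O-acylation with an anhydride forms the ester at oxygen without touching the C1'–O bond (retention), and the amine-free medium avoids the base-induced redox isomerisation of γ-hydroxy ynones to enediones that would destroy C1'.

Step 4
Reactants: 8 (R)-2-oxooct-3-yn-5-yl acetate; 9 iodotrimethylsilane; 10 N-bromosuccinimide
Product: 12 (R,E)-3-bromo-4-iodo-2-oxooct-3-en-5-yl acetate, via siloxyallene 11 (not isolated)
Conditions: Me3SiI (1.0 equiv), CH2Cl2, −78 to −40 °C; NBS (1.05 equiv), −78 to −20 °C, dark; aq Na2S2O3/NaHCO3
Reagents that add atoms: iodotrimethylsilane C[Si](C)(C)I; N-bromosuccinimide O=C1CCC(=O)N1Br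
Why: Proposed new method: Me3SiI silylates the ketone oxygen and delivers iodide to the β-carbon C3, giving siloxyallene 11, whose enol-ether lobe at C4 lies in the plane of the C3 substituents; NBS should be taken up by the lobe anti to the C3–I bond (the anti rule of nucleophilic additions to alkynes, reinforced by I/Br repulsion and by C1' turning only its hydrogen into that plane), which puts Br trans to I and I cis to the acetyl group, also the expected thermodynamic trans-dihalide; the closest known reactions are the Me3SiI- or MgI2-mediated β-iodo Baylis–Hillman (halo-aldol) couplings of ynones, in which the same β-iodoallenolate is trapped by aldehydes, and the α-bromination of silyl enol ethers and siloxyallenes with NBS; no stereocentre is formed and C1' is untouched.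

Step 5
Reactants: 12 (R,E)-3-bromo-4-iodo-2-oxooct-3-en-5-yl acetate; 13 carbon monoxide
Product: 15 (R)-1-(4-bromo-5-methylene-2-oxo-2,5-dihydrofuran-3-yl)butyl acetate, via acylpalladium iodide 14 (not isolated)
Conditions: Pd(PPh3)4 (5 mol %), Et3N (2 equiv), CO (10 atm), dry toluene, 50 °C
Reagents that add atoms: carbon monoxide [C-]#[O+]
Why: Zerovalent palladium inserts into the C3–I bond, CO undergoes migratory insertion to give acylpalladium iodide 14 (bond C2–C3), and the oxygen of the acetyl group, held cis across C3=C4, attacks the acyl carbon while Et3N takes up a C6 proton and the iodide, releasing the enol lactone (bond O1–C2) and zerovalent palladium. This is the known palladium-catalysed carbonylative lactonisation of (Z)-β-iodoenones and o-iodoaryl ketones, in which an internal O-enolate traps the acylpalladium to give γ-ylidene butenolides and ylidene phthalides. Ring A closes by a 5-exo-trig attack of O1 on C2; C-acylation through C6 would be a disfavoured 5-(enolendo)-exo-trig closure to a cyclopentenedione, and because C4 carries no hydrogen the proton can leave only from C6, so the exocyclic methylene is the only enol lactone possible. No stereocentre is created: C1' is a spectator whose C–H bond is held in the alkene plane by allylic strain against the C4 bromine, out of overlap with the enone π system, so Et3N should not remove it, and the C3=C4 geometry simply becomes the ring double bond. The step needs insertion at C3–I ahead of C4–Br and of the allylic C1'–OAc; the C–I bond is the weaker one and sits at the electrophilic β-carbon of the enone, the position at which (E)-2,3-dihaloacrylates are known to couple selectively, while the tetrasubstituted electron-poor alkene binds palladium too poorly for acetate ionisation. CO pressure lets insertion outrun loss of bromide from the β-bromovinylpalladium species, toluene takes the iodide out of solution as its ammonium salt, and the dry, alcohol-free medium at 50 °C leaves the C4–Br bond of the product no productive pathway.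

Step 6
Reactants: 15 (R)-1-(4-bromo-5-methylene-2-oxo-2,5-dihydrofuran-3-yl)butyl acetate; 16 bromine
Product: 18 (R)-1-[(5Z)-4-bromo-5-(bromomethylene)-2-oxo-2,5-dihydrofuran-3-yl]butyl acetate, via tribromide adduct 17 (not isolated)
Conditions: Br2 (1.0 equiv), CH2Cl2, 0 °C, dark; then i-Pr2NEt (1.2 equiv), 0 °C to rt
Reagents that add atoms: bromine BrBr
Why: Bromination–dehydrobromination of a 5-methylene-2(5H)-furanone: Br2 adds to the electron-rich enol-ester bond C5=C6 rather than to the carbonyl- and bromine-deactivated C3=C4, and anti elimination of HBr from the labile tertiary C5 bromide passes through the conformer in which the C6 bromine lies next to O1 and away from the C4 bromine, which gives the (Z)-alkene and leaves C1' untouched.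

Compound list
1 | rac-hex-1-yn-3-ol | CCCC(O)C#C | starting material
2 | (R)-hex-1-yn-3-ol | CCC[C@@H](O)C#C | intermediate
3 | N-methoxy-N-methylacetamide | CON(C)C(C)=O | starting material
4 | dilithium O,C-dianion of (R)-hex-1-yn-3-ol | CCC[C@@H]([O-])C#[C-].[Li+].[Li+] | intermediate
5 | dilithium (5R)-2-[methoxy(methyl)amino]oct-3-yne-2,5-diolate (tetrahedral adduct, C2 unassigned) | CCC[C@@H]([O-])C#CC(C)([O-])N(C)OC.[Li+].[Li+] | intermediate
6 | (R)-5-hydroxyoct-3-yn-2-one | CCC[C@@H](O)C#CC(C)=O | intermediate
7 | acetic anhydride | CC(=O)OC(C)=O | starting material
8 | (R)-2-oxooct-3-yn-5-yl acetate | CCC[C@@H](OC(C)=O)C#CC(C)=O | intermediate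
9 | iodotrimethylsilane | C[Si](C)(C)I | starting material
10 | N-bromosuccinimide | O=C1CCC(=O)N1Br | starting material
11 | (5R)-4-iodo-2-(trimethylsilyloxy)octa-2,3-dien-5-yl acetate (allene axis unassigned) | CCC[C@@H](OC(C)=O)C(I)=C=C(C)O[Si](C)(C)C | intermediate
12 | (R,E)-3-bromo-4-iodo-2-oxooct-3-en-5-yl acetate (I cis to acetyl; E only because Br outranks the acyl carbon) | CCC[C@@H](OC(C)=O)/C(I)=C(\Br)C(C)=O | intermediate
13 | carbon monoxide | [C-]#[O+] | starting material
14 | acylpalladium iodide from 12 and CO (divalent palladium; the two PPh3 ligands are left out of the SMILES) | CCC[C@@H](OC(C)=O)/C(C(=O)[Pd]I)=C(\Br)C(C)=O | intermediate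
15 | (R)-1-(4-bromo-5-methylene-2-oxo-2,5-dihydrofuran-3-yl)butyl acetate | CCC[C@@H](OC(C)=O)C1=C(Br)C(=C)OC1=O | intermediate
16 | bromine | BrBr | starting material
17 | (1R)-1-[4,5-dibromo-5-(bromomethyl)-2-oxo-2,5-dihydrofuran-3-yl]butyl acetate (both C5 epimers) | CCC[C@@H](OC(C)=O)C1=C(Br)C(Br)(CBr)OC1=O | intermediate
18 | (R)-1-[(5Z)-4-bromo-5-(bromomethylene)-2-oxo-2,5-dihydrofuran-3-yl]butyl acetate | CCC[C@@H](OC(C)=O)C1=C(Br)/C(=C/Br)OC1=O | target

Total step count: 6. Longest linear sequence: 6 (from 1).

Steps most likely to fail

Step 4. Three processes threaten it: capture of the bromonium source on the face syn to iodine (loss of alkene geometry), halogen scrambling when stray iodide is oxidised by NBS, and slow cleavage of the acetate by Me3SiI. The fallback sets out from 8 and gives up the mixed dihalide. Br2 in CH2Cl2 at 0 °C adds anti across the ynone, a well-known route to (E)-2,3-dibromo enones and enoates. It gives (R,E)-3,4-dibromo-2-oxooct-3-en-5-yl acetate F1, with no regiochemical question because both halogens are alike. This dibromide is then carbonylated itself (Pd(OAc)2, Xantphos, Et3N, CO, toluene, 80 °C). Site selection now rests on the electronic activation of the β C3–Br bond over the α C4–Br bond, as in the β-selective couplings of (E)-2,3-dibromoacrylates. The same two ring bonds form, and the route is rejoined at 15.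

Step 5. Four processes threaten it: loss of bromide from the vinylpalladium species with return to the alkyne, slow capture by the enol oxygen that leaves time for hydrodeiodination, ionisation of the allylic acetate, and polymerisation of the methylene lactone at the reaction temperature. The fallback sets out from 12 and still inserts CO at C3, but hands the acylpalladium to water instead of the enol. Hydroxycarbonylation of the vinyl iodide (PdCl2(PPh3)2, Et3N, CO, wet THF, 40 °C) should give (1R)-1-(4-bromo-5-hydroxy-5-methyl-2-oxo-2,5-dihydrofuran-3-yl)butyl acetate F2, the ring form in which cis-β-acylacrylic acids rest. A separate dehydration with P2O5 in CH2Cl2, the usual way from such lactols to 5-methylene furanones, comes back to the route at 15.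

Step 6. Four processes threaten it: poor Z/E control in the elimination, conjugate addition of bromine across C3 to C6, hydrolysis of the tertiary bromide, and attack of the amine at C4. The fallback sets out from 15 and replaces the base-induced elimination by an acid-mediated, equilibrating one. NBS in aqueous THF forms the bromohydrin, (1R)-1-[4-bromo-5-(bromomethyl)-5-hydroxy-2-oxo-2,5-dihydrofuran-3-yl]butyl acetate F3. P2O5 in refluxing CH2Cl2 dehydrates it through the oxygen-stabilised C5 cation, so the more stable (Z)-bromomethylene geometry should result. The route is rejoined at 18.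

Further compounds
F1 | step 4 | (R,E)-3,4-dibromo-2-oxooct-3-en-5-yl acetate | CCC[C@@H](OC(C)=O)/C(Br)=C(\Br)C(C)=O
F2 | step 5 | (1R)-1-(4-bromo-5-hydroxy-5-methyl-2-oxo-2,5-dihydrofuran-3-yl)butyl acetate (both C5 epimers) | CCC[C@@H](OC(C)=O)C1=C(Br)C(C)(O)OC1=O
F3 | step 6 | (1R)-1-[4-bromo-5-(bromomethyl)-5-hydroxy-2-oxo-2,5-dihydrofuran-3-yl]butyl acetate (both C5 epimers) | CCC[C@@H](OC(C)=O)C1=C(Br)C(O)(CBr)OC1=O
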